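**Retrosynthetic overview**
1. Target 26 ⇐ bis-MOM butenolide 25 ⇐ α-hydroxy ketone 23 (a ketenylidene ylide adds C18–C19 and closes the lactone) ⇐ hydroxy ester 21, whose C16 is bought as methyl (R)-glycidate and joined at C15 to the C14 alkenylmagnesium.
2. The Z-C13=C14 alkene with its C25 hydroxymethyl ⇐ copper-catalysed anti-carbomagnesiation of propargyl alcohol by the C12 Grignard reagent, then iodine.
3. The C8 methyl ⇐ nickel-catalysed C8–O methylation that opens a temporary dihydrofuran (O on C8, C11–C12 arm on C9) in tricycle 10.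
4. Key step: acyclic enynol 7 (geranyl–CH2–C≡C–CH2CH2OH) → 10. The enabling feature is the tetrasubstituted C8=C9 alkene of ring B next to quaternary C10: C8 and C9 are read as the two carbons of an alkyne, and the C11–C12 arm on C9 ends in an oxygen that can capture a cation at C8 (five-membered oxacycle) but not at C9 (four-membered).
5. Order of ring formation: ring A (C1–C5, C10) → five-membered ring C5–C6–C7–C8–C10 → ring B (C5–C10) by 1,2-shift of C10 from C8 to C9 → temporary dihydrofuran (removed in step 4) → butenolide (step 11).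

Key step: step 3

Remark (assumption): the antipode of the chiral acid in step 3 is taken to be the one that gives the (5S,10S) series, the series of (−)-ambrox; both antipodes are accessible.
Conventions: C1–C10 are the decalin carbons (C10 quaternary, C5 the ring-fusion CH, C8 and C9 the alkene carbons), C11–C16 the chain, C17–C19 the butenolide β, α and carbonyl carbons, C24 the hydroxymethyl on C17, C25 the hydroxymethyl on C13. Dec = (4aS,8aS)-2,5,5,8a-tetramethyl-3,4,4a,5,6,7,8,8a-octahydronaphthalen-1-yl (attached through C9).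

**Step 1**
Reactants: 1 geranyl bromide; 2 propargyl bromide
Product: 4 (5E)-6,10-dimethylundeca-5,9-dien-1-yne, via 1,3-dilithiopropyne 3 (not isolated)
Conditions: 2, n-BuLi (2 equiv), TMEDA, Et2O/hexane, −78 °C; then 1, −78 → 20 °C; H2O
Reagents that add atoms: none
Why: SN2 alkylation of the allylic bromide by the sp3 carbon of 1,3-dilithiopropyne (propargylation of an allylic halide) leaves the acetylide end free and the E alkene untouched; no stereocenter is formed.

**Step 2**
Reactants: 4 (5E)-6,10-dimethylundeca-5,9-dien-1-yne; 5 ethylene oxide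
Product: 7 (7E)-8,12-dimethyltrideca-7,11-dien-3-yn-1-ol, via lithium acetylide 6 (not isolated)
Conditions: n-BuLi, THF, −78 °C; 5, DMPU, −78 → 20 °C; H2O
Reagents that add atoms: none
Why: Ring opening of oxirane by a lithium acetylide in a dipolar cosolvent (alkynylation of an epoxide) installs C11–C12 and the hydroxyl that later serves as the internal trap; no stereocenter is formed.

**Step 3**
Reactants: 7 (7E)-8,12-dimethyltrideca-7,11-dien-3-yn-1-ol
Product: 10 tricyclic enol ether (5aS,9aS)-6,6,9a-trimethyl-1,2,4,5,5a,6,7,8,9,9a-decahydronaphtho[2,1-b]furan, via trans-hydrindane vinyl cation 8 (not isolated), via ring B cyclohexenyl cation 9 (not isolated)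
Conditions: confined chiral imidodiphosphorimidate Brønsted acid (IDPi; two 3,3'-diaryl-BINOL phosphoryl units, N-perfluoroalkylsulfonyl groups; 5 mol%), perfluoro-tert-butanol, high dilution, −40 → −20 °C; then Et3N
Reagents that add atoms: none
Why: Proposed new method: the confined chiral acid protonates the terminal C3=C4 alkene, the C4 cation closes ring A on the E-C5=C10 alkene (6-endo-trig, chair) and the resulting C10 cation adds to the nearer alkyne carbon C8 (5-exo-dig), giving the trans-fused five-membered ring C5–C6–C7–C8–C10 with a linear exocyclic vinyl cation at C9 (8); the C8–C10 bond then shifts across the C=C to C9, a 1,2-shift that expands this ring to the six-membered ring B and leaves a ring B vinyl cation at C8 (9), which the C12 hydroxyl caps by 5-endo closure to the temporary dihydrofuran. The closest known reaction is the chiral-Brønsted-acid-catalysed cyclization of homofarnesol to ambrox, of which 7 is the alkyne analogue; the exo closure follows the behaviour of dialkylalkyne terminators in cation–olefin cyclizations, and 1,2-alkyl shifts across the double bond that interconvert exocyclic (cycloalkylidene)alkyl and endocyclic cycloalkenyl vinyl cations are known from vinyl triflate solvolysis. C5 and C10 are set in one event: their trans relationship comes from anti addition across the E alkene through a chair, and the absolute sense from the chiral counter-anion that holds the substrate during the first C–C bond formation. The step needs ring expansion to outrun capture of 8, which the design secures because the hydroxyl cannot reach C9 (a four-membered oxete would result) and neither the bulky counter-anion nor the perfluorinated solvent is nucleophilic, so the equilibrating vinyl cations drain through 9, the only one with an intramolecular trap. It also needs C10 and not C7 to migrate, which the higher migratory aptitude of the quaternary carbon and the relief of strain in the trans-hydrindane should secure.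

**Step 4**
Reactants: 10 tricyclic enol ether
Product: 11 2-Dec-ethan-1-ol
Conditions: MeMgBr (3 equiv), NiCl2(PCy3)2 (10 mol%), toluene, 90 °C; H2O
Reagents that add atoms: methylmagnesium bromide, C[Mg]Br
Why: Nickel-catalysed Kumada-type cross-coupling with C(sp2)–O cleavage of a cyclic enol ether (ring-opening alkylation of 2,3-dihydrofurans) puts the methyl on C8 with the alkene fixed at C8=C9 and releases the C12 alkoxide, so the temporary ring is removed; no stereocenter changes.

**Step 5**
Reactants: 11 2-Dec-ethan-1-ol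
Product: 12 2-Dec-ethyl bromide
Conditions: CBr4, PPh3, CH2Cl2, 0 °C
Reagents that add atoms: carbon tetrabromide, BrC(Br)(Br)Br
Why: Appel bromination of a primary alcohol under neutral conditions that leave the tetrasubstituted alkene in place; no stereocenter changes.

**Step 6**
Reactants: 12 2-Dec-ethyl bromide; 13 propargyl alcohol
Product: 17 (2Z)-2-(2-Dec-ethyl)-3-iodoprop-2-en-1-ol, via chloromagnesium propargyl alkoxide 14 (not isolated), via Grignard reagent 15 (not isolated), via oxamagnesacycle 16 (not isolated)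
Conditions: 13 (1.5 equiv), i-PrMgCl (1.5 equiv), THF, 0 °C; separately 12, Mg, THF, 40 °C; combine, CuI (10 mol%), 20 → 35 °C; I2, −20 °C; H2O, aq. Na2S2O3 wash
Reagents that add atoms: iodine, II
Why: Copper-catalysed anti-carbomagnesiation of a propargylic alkoxide puts the alkyl group on the internal alkyne carbon (C13) and magnesium on the terminal carbon (C14) cis to the alkoxide in a five-membered chelate, so iodinolysis with retention gives the Z-iodoalkene in which the C25 hydroxymethyl and the later C15 are cis; no stereocenter is formed.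

**Step 7**
Reactants: 17 (2Z)-2-(2-Dec-ethyl)-3-iodoprop-2-en-1-ol
Product: 18 MOM ether (3Z)-1-Dec-4-iodo-3-[(methoxymethoxy)methyl]but-3-ene
Conditions: MOMCl, i-Pr2NEt, CH2Cl2, 0 → 20 °C
Reagents that add atoms: chloromethyl methyl ether, COCCl
Why: O-alkylation of the allylic alcohol with a chloromethyl ether (acetal protection); an acetal is chosen because a silyl ether cis to the later alkenyl metal could migrate from oxygen to carbon.

**Step 8**
Reactants: 18 MOM ether; 19 methyl (R)-glycidate
Product: 21 methyl (2R,4Z)-7-Dec-2-hydroxy-5-[(methoxymethoxy)methyl]hept-4-enoate, via alkenylmagnesium chloride 20 (not isolated)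
Conditions: i-PrMgCl·LiCl, THF, −20 → 0 °C; CuI (10 mol%), 19, −40 → −20 °C; H2O
Reagents that add atoms: none
Why: Iodine–magnesium exchange with retention of alkene geometry, then copper-catalysed SN2 opening of the glycidic ester at its CH2 carbon (C15), which does not touch the epoxide stereocenter, so C16 arrives as R from the purchased epoxide.

**Step 9**
Reactants: 21 hydroxy ester
Product: 22 (2R,4Z)-7-Dec-2-hydroxy-N-methoxy-5-[(methoxymethoxy)methyl]-N-methylhept-4-enamide
Conditions: MeNH(OMe)·HCl, i-PrMgCl (excess), THF, −20 → 0 °C; H2O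
Reagents that add atoms: N,O-dimethylhydroxylamine hydrochloride, CNOC.Cl
Why: Aminolysis of the ester by the magnesium amide of N,O-dimethylhydroxylamine (N-methoxy-N-methylamide formation); C16 is held as its magnesium alkoxide, which disfavours deprotonation at that carbon.

**Step 10**
Reactants: 22 N-methoxy-N-methylamide
Product: 23 (3R,5Z)-8-Dec-3-hydroxy-1-(methoxymethoxy)-6-[(methoxymethoxy)methyl]oct-5-en-2-one
Conditions: Bu3SnCH2OCH2OMe, n-BuLi, THF, −78 °C (3 equiv of the lithium reagent); add 22, −78 °C; pH 7 buffer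
Reagents that add atoms: tributyl[(methoxymethoxy)methyl]stannane, CCCC[Sn](CCCC)(CCCC)COCOC
Why: Addition of an α-alkoxy organolithium (from tin–lithium exchange) to the N-methoxy-N-methylamide, whose chelated tetrahedral intermediate stops at the ketone and so delivers C24; the C16 alkoxide shields the adjacent carbon from enolization.

**Step 11**
Reactants: 23 α-hydroxy ketone
Product: 25 (5R)-4-[(methoxymethoxy)methyl]-5-[(2Z)-5-Dec-3-[(methoxymethoxy)methyl]pent-2-en-1-yl]furan-2(5H)-one, via ester ylide 24 (not isolated)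
Conditions: Ph3P=C=C=O, toluene, 80 → 100 °C
Reagents that add atoms: (triphenylphosphoranylidene)ketene, O=C=C=P(c1ccccc1)(c1ccccc1)c1ccccc1
Why: Addition of the C16 hydroxyl to the ketenylidene ylide gives an ester ylide that closes by intramolecular Wittig olefination onto the C17 ketone (the butenolide synthesis used for cardenolide rings from α-hydroxy ketones); no bond to C16 is broken, so it stays R.

**Step 12**
Reactants: 25 bis-MOM butenolide
Product: 26 16-epi-luffarin L, (5R)-4-(hydroxymethyl)-5-[(2Z)-5-Dec-3-(hydroxymethyl)pent-2-en-1-yl]furan-2(5H)-one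
Conditions: HCl (cat., from AcCl), MeOH, 40 °C
Reagents that add atoms: none
Why: Acid-catalysed transacetalization of both methoxymethyl ethers to dimethoxymethane; the lactone, both alkenes and C16 should be stable to dilute methanolic acid.

**Compound list**
1 | geranyl bromide, (2E)-1-bromo-3,7-dimethylocta-2,6-diene | BrC/C=C(\C)CCC=C(C)C | starting material
2 | propargyl bromide, 3-bromoprop-1-yne | BrCC#C | starting material
3 | 1,3-dilithiopropyne | [Li]CC#C[Li] | intermediate
4 | (5E)-6,10-dimethylundeca-5,9-dien-1-yne | C#CCC/C=C(\C)CCC=C(C)C | intermediate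
5 | ethylene oxide (oxirane) | C1CO1 | starting material
6 | lithium acetylide of 4, [(5E)-6,10-dimethylundeca-5,9-dien-1-yn-1-yl]lithium | [Li]C#CCC/C=C(\C)CCC=C(C)C | intermediate
7 | (7E)-8,12-dimethyltrideca-7,11-dien-3-yn-1-ol | OCCC#CCC/C=C(\C)CCC=C(C)C | intermediate
8 | trans-hydrindane vinyl cation, 3-hydroxy-1-[(3aS,7aS)-4,4,7a-trimethyloctahydro-1H-inden-1-ylidene]propan-1-ylium (five-membered ring C5–C6–C7–C8–C10, cation at exocyclic C9) | OCC[C+]=C1[C@@]2(C)CCCC(C)(C)[C@@H]2CC1 | intermediate
9 | ring B cyclohexenyl cation, (4aS,8aS)-1-(2-hydroxyethyl)-5,5,8a-trimethyl-3,4,4a,5,6,7,8,8a-octahydronaphthalen-2-ylium (cation at C8) | [C+]1=C(CCO)[C@@]2(C)CCCC(C)(C)[C@@H]2CC1 | intermediate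
10 | tricyclic enol ether, (5aS,9aS)-6,6,9a-trimethyl-1,2,4,5,5a,6,7,8,9,9a-decahydronaphtho[2,1-b]furan | O3C1=C(CC3)[C@@]2(C)CCCC(C)(C)[C@@H]2CC1 | intermediate
11 | 2-Dec-ethan-1-ol, 2-[(4aS,8aS)-2,5,5,8a-tetramethyl-3,4,4a,5,6,7,8,8a-octahydronaphthalen-1-yl]ethan-1-ol | CC1=C(CCO)[C@@]2(C)CCCC(C)(C)[C@@H]2CC1 | intermediate
12 | 2-Dec-ethyl bromide | CC1=C(CCBr)[C@@]2(C)CCCC(C)(C)[C@@H]2CC1 | intermediate
13 | propargyl alcohol, prop-2-yn-1-ol | C#CCO | starting material
14 | chloromagnesium prop-2-yn-1-olate | C#CCO[Mg]Cl | intermediate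
15 | (2-Dec-ethyl)magnesium bromide | CC1=C(CC[Mg]Br)[C@@]2(C)CCCC(C)(C)[C@@H]2CC1 | intermediate
16 | 4-(2-Dec-ethyl)-2,5-dihydro-1,2-oxamagnesole (magnesium on C14 cis to the C25 oxygen) | CC1=C(CCC3=C[Mg]OC3)[C@@]2(C)CCCC(C)(C)[C@@H]2CC1 | intermediate
17 | (2Z)-2-(2-Dec-ethyl)-3-iodoprop-2-en-1-ol | CC1=C(CC/C(=C/I)CO)[C@@]2(C)CCCC(C)(C)[C@@H]2CC1 | intermediate
18 | (3Z)-1-Dec-4-iodo-3-[(methoxymethoxy)methyl]but-3-ene | CC1=C(CC/C(=C/I)COCOC)[C@@]2(C)CCCC(C)(C)[C@@H]2CC1 | intermediate
19 | methyl (R)-glycidate, methyl (2R)-oxirane-2-carboxylate | COC(=O)[C@H]1CO1 | starting material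
20 | [(1Z)-4-Dec-2-[(methoxymethoxy)methyl]but-1-en-1-yl]magnesium chloride | CC1=C(CC/C(=C/[Mg]Cl)COCOC)[C@@]2(C)CCCC(C)(C)[C@@H]2CC1 | intermediate
21 | methyl (2R,4Z)-7-Dec-2-hydroxy-5-[(methoxymethoxy)methyl]hept-4-enoate | CC1=C(CC/C(=C/C[C@@H](O)C(=O)OC)COCOC)[C@@]2(C)CCCC(C)(C)[C@@H]2CC1 | intermediate
22 | (2R,4Z)-7-Dec-2-hydroxy-N-methoxy-5-[(methoxymethoxy)methyl]-N-methylhept-4-enamide | CC1=C(CC/C(=C/C[C@@H](O)C(=O)N(C)OC)COCOC)[C@@]2(C)CCCC(C)(C)[C@@H]2CC1 | intermediate
23 | (3R,5Z)-8-Dec-3-hydroxy-1-(methoxymethoxy)-6-[(methoxymethoxy)methyl]oct-5-en-2-one | CC1=C(CC/C(=C/C[C@@H](O)C(=O)COCOC)COCOC)[C@@]2(C)CCCC(C)(C)[C@@H]2CC1 | intermediate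
24 | ester ylide, the (triphenylphosphoranylidene)acetate of the C16 hydroxyl of 23 | CC1=C(CC/C(=C/C[C@@H](OC(=O)C=P(c3ccccc3)(c3ccccc3)c3ccccc3)C(=O)COCOC)COCOC)[C@@]2(C)CCCC(C)(C)[C@@H]2CC1 | intermediate
25 | (5R)-4-[(methoxymethoxy)methyl]-5-[(2Z)-5-Dec-3-[(methoxymethoxy)methyl]pent-2-en-1-yl]furan-2(5H)-one | CC1=C(CC/C(=C/C[C@H]3OC(=O)C=C3COCOC)COCOC)[C@@]2(C)CCCC(C)(C)[C@@H]2CC1 | intermediate
26 | 16-epi-luffarin L, (5R)-4-(hydroxymethyl)-5-[(2Z)-3-(hydroxymethyl)-5-[(4aS,8aS)-2,5,5,8a-tetramethyl-3,4,4a,5,6,7,8,8a-octahydronaphthalen-1-yl]pent-2-en-1-yl]furan-2(5H)-one | CC1=C(CC/C(=C/C[C@H]2OC(=O)C=C2CO)CO)[C@@]2(C)CCCC(C)(C)[C@@H]2CC1 | target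

**Step count and risks**
Total step count: 12. Longest linear sequence: 12 steps (from geranyl bromide 1; all other inputs are purchased).

Steps most likely to fail:

Step 3 (Proposed new method). What may go wrong: capture or elimination of the C10 or C9 cation before the 1,2-shift, migration of C7 in place of C10, acid-induced loss of the enol ether, or weak enantiofacial control at the first ring closure. Fallback with known chemistry, setting out from 4 and returning at 11 (it gives up the alkyne terminator): zirconium-catalysed carboalumination of 4 (AlMe3, Cp2ZrCl2, CH2Cl2), then n-BuLi and ethylene oxide, gives (3E,7E)-homofarnesol F1. The established chiral-Brønsted-acid (IDPi) cyclization of this trienol in perfluoro-tert-butanol gives (−)-ambrox F2 with the same C5 and C10 configuration. Acylative cleavage of the tertiary C8–O bond (Ac2O, FeCl3, 0 °C), followed by acid equilibration of the alkene into the tetrasubstituted C8=C9 position (TsOH, toluene), gives 2-Dec-ethyl acetate F3. Methanolysis (K2CO3, MeOH) returns alcohol 11.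

Step 4. What may go wrong: slow insertion of nickel into the hindered, tetrasubstituted C8–O bond, so that the enol ether is recovered or hydrolysed on work-up. Fallback setting out from 10 and returning at 11: hydrolysis (1 M HCl, THF) gives the ketol (4aS,8aS)-1-(2-hydroxyethyl)-5,5,8a-trimethyloctahydronaphthalen-2(1H)-one F4 (C9 epimers, of no consequence). Wittig methylenation with excess Ph3P=CH2 (toluene, 80 °C) gives the exocyclic alkene 2-(5,5,8a-trimethyl-2-methylidenedecahydronaphthalen-1-yl)ethan-1-ol F5 (ring fusion as in 11). Benzoylation (BzCl, pyridine) gives its benzoate F6. Acid-mediated migration of the exocyclic double bond into the thermodynamically preferred tetrasubstituted C8=C9 position (TsOH, toluene, 80 °C) gives 2-Dec-ethyl benzoate F7. Methanolysis (K2CO3, MeOH) returns 11.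

Step 11. What may go wrong: enolization of the α-hydroxy ketone by the basic ylide competing with O-acylation of the hindered secondary hydroxyl, which would erode the C16 configuration or transpose the ketol. Fallback setting out from 23 and returning at 25: esterification of the C16 hydroxyl with diethylphosphonoacetic acid under neutral carbodiimide conditions (DCC, DMAP cat., CH2Cl2, 0 °C) gives the phosphonoacetate F8. It is closed by intramolecular Horner–Wadsworth–Emmons olefination under mild lithium chloride/amine conditions (LiCl, i-Pr2NEt, MeCN, 20 °C) to 25.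

**Further compounds**
F1 | step 3 | (3E,7E)-homofarnesol, (3E,7E)-4,8,12-trimethyltrideca-3,7,11-trien-1-ol | OCC/C=C(\C)CC/C=C(\C)CCC=C(C)C
F2 | step 3 | (−)-ambrox, (3aR,5aS,9aS,9bR)-3a,6,6,9a-tetramethyldodecahydronaphtho[2,1-b]furan | C[C@]1(OCC3)[C@H]3[C@@]2(C)CCCC(C)(C)[C@@H]2CC1
F3 | step 3 | 2-Dec-ethyl acetate | CC1=C(CCOC(C)=O)[C@@]2(C)CCCC(C)(C)[C@@H]2CC1
F4 | step 4 | (4aS,8aS)-1-(2-hydroxyethyl)-5,5,8a-trimethyloctahydronaphthalen-2(1H)-one (C9 epimers) | O=C1C(CCO)[C@@]2(C)CCCC(C)(C)[C@@H]2CC1
F5 | step 4 | 2-(5,5,8a-trimethyl-2-methylidenedecahydronaphthalen-1-yl)ethan-1-ol (ring fusion as in 11) | C=C1C(CCO)[C@@]2(C)CCCC(C)(C)[C@@H]2CC1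
F6 | step 4 | 2-(5,5,8a-trimethyl-2-methylidenedecahydronaphthalen-1-yl)ethyl benzoate (ring fusion as in 11) | C=C1C(CCOC(=O)c3ccccc3)[C@@]2(C)CCCC(C)(C)[C@@H]2CC1
F7 | step 4 | 2-Dec-ethyl benzoate | CC1=C(CCOC(=O)c3ccccc3)[C@@]2(C)CCCC(C)(C)[C@@H]2CC1
F8 | step 11 | (diethoxyphosphoryl)acetate of the C16 hydroxyl of 23 | CC1=C(CC/C(=C/C[C@@H](OC(=O)CP(=O)(OCC)OCC)C(=O)COCOC)COCOC)[C@@]2(C)CCCC(C)(C)[C@@H]2CC1
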